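**Strategy.** Each half of the target is the same cis-fused decalin in which ring B carries, on adjacent carbons, the angular C10 methyl (cis to H5), the C9 arm and the methyl-bearing C8. The plan cuts the C11–C12 bridge into two C9 acetic acid arms and builds the C10/C9 pair in one operation: a methyl cuprate adds to C10 of a ring-B enone and the resulting C8–C9 enolate is alkylated at C9 by an iodoacetate, setting both stereocentres and leaving the C8 ketone for either half. The precursor is an enantiopure 3α-silyloxy-4,4-dimethyl-5β-Δ9(10)-octalin-8-one, reached from a 2-tetralone by reduction and Birch chemistry; a mixed Kolbe electrolysis joins the halves.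

Key step: step 6

Remark on the chemistry: decalin numbering is used (ring A = C1–C5, C10; ring B = C5–C10; C3 carbinol, C4 gem-dimethyl, C9 arm, C11–C12 bridge; primes for the saturated half), and β is the face of the C10 methyl. Read this way, both halves of the target are 3α-OH (3R), 5β-H, 10β-CH3 and 9β-arm, and the saturated half is 8′α-CH3. The supplied precursor and product structures agree with this and need no correction.

**Step 1**
Reactants: 1 6-methoxy-2-tetralone; 2 iodomethane
Product: 4 6-methoxy-1,1-dimethyl-2-tetralone, via monomethyl ketone 3 (not isolated)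
Conditions: NaH (2.2 equiv), MeI (2.5 equiv), THF, 0 °C to rt
Reagents that add atoms: iodomethane 2, CI
Why: Double enolate C-alkylation; the benzylic C1–H bonds of a 2-tetralone are the most acidic, so both methyl groups go to C1 (the future C4) and no stereocentre is formed.

**Step 2**
Reactants: 4 6-methoxy-1,1-dimethyl-2-tetralone
Product: 5 (R)-6-methoxy-1,1-dimethyl-1,2,3,4-tetrahydronaphthalen-2-ol
Conditions: (S)-1-methyl-3,3-diphenyltetrahydro-1H,3H-pyrrolo[1,2-c][1,3,2]oxazaborole (10 mol%), BH3·SMe2, THF, −20 °C; MeOH quench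
Reagents that add atoms: none
Why: Corey–Bakshi–Shibata reduction; the catalyst distinguishes the quaternary C1 side (large) from the CH2 side (small), and the (S)-oxazaborolidine should give the (R)-carbinol (future C3), as it does with tert-alkyl methyl ketones.

**Step 3**
Reactants: 5 (R)-6-methoxy-1,1-dimethyl-1,2,3,4-tetrahydronaphthalen-2-ol
Product: 8 (4aS,6R)-6-hydroxy-5,5-dimethyl-4,4a,5,6,7,8-hexahydronaphthalen-2(3H)-one [decalin numbering: (3R,5S)-3α-hydroxy-4,4-dimethyl-5β-H-Δ9(10)-octalin-8-one], via dihydroanisole 6 (not isolated), via nonconjugated enone 7 (not isolated)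
Conditions: Li, NH3(l), THF, tBuOH, −78 to −33 °C, NH4Cl quench; then 3 M HCl, MeOH–THF, rt to 50 °C
Reagents that add atoms: water, O
Why: Birch reduction of the anisole ring followed by acid hydrolysis of the enol ether and conjugation, as in the classical 19-nor-steroid sequence; C5 is protonated anti to the pseudoaxial 4α-methyl and stays epimerisable through the dienol, so the epimer with O3 and C6 both equatorial on ring A (H5 trans to O3) should predominate, and any minor C5 epimer is separated and re-equilibrated.

**Step 4**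
Reactants: 8 (3R,5S)-3α-hydroxy-4,4-dimethyl-5β-Δ9(10)-octalin-8-one
Product: 9 (3R,5S)-3α-(tert-butyldimethylsilyloxy)-4,4-dimethyl-5β-Δ9(10)-octalin-8-one
Conditions: TBSOTf, 2,6-lutidine, CH2Cl2, −78 to 0 °C
Reagents that add atoms: tert-butyldimethylsilyl trifluoromethanesulfonate, CC(C)(C)[Si](C)(C)OS(=O)(=O)C(F)(F)F
Why: O-Silylation of a hindered secondary alcohol with a silyl triflate and a non-nucleophilic base; the enone and C5 are not touched at low temperature.

**Step 5**
Reactants: 10 tert-butyl bromoacetate
Product: 11 tert-butyl iodoacetate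
Conditions: NaI, acetone, rt, dark
Reagents that add atoms: sodium iodide, [Na+].[I-]
Why: Finkelstein halide exchange, driven by precipitation of NaBr, gives the more reactive alkylating agent fresh for the next step.

**Step 6**
Reactants: 9 (3R,5S)-3α-(tert-butyldimethylsilyloxy)-4,4-dimethyl-5β-Δ9(10)-octalin-8-one; 11 tert-butyl iodoacetate
Product: 13 tert-butyl [3α-(tert-butyldimethylsilyloxy)-4,4,10β-trimethyl-8-oxo-5β-decalin-9β-yl]acetate (cis-fused keto ester; 9α-H), via lithium enolate 12 (not isolated)
Conditions: CuI, MeLi (2 equiv per Cu), Et2O, 0 °C; 9, −20 to 0 °C; then THF, HMPA, 11, −40 °C to rt; aq. NH4Cl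
Reagents that add atoms: lithium dimethylcuprate, [Li+].C[Cu-]C; tert-butyl iodoacetate 11, CC(C)(C)OC(=O)CI
Why: Me2CuLi transfers methyl to C10 of the enone by 1,4-addition and leaves the regiodefined C8–C9 lithium enolate 12, which is alkylated at C9 by the primary iodide 11 in an SN2 step; no ring is closed. The closest known reaction type is cuprate addition to Δ1(9)-2-octalones with alkylation of the specific enolate in the same flask. C10 is controlled by C5 and the axial 4α-methyl: delivery from the β face is axial to ring B but equatorial to ring A and avoids the syn-axial 4α-methyl, so the new methyl ends cis to H5. C9 is controlled by the cis ring fusion: ring A with its 4α-methyl covers the α face of the enolate, so 11 enters from the convex β face, and the 9β arm is also the equatorial, thermodynamically preferred epimer at this enolisable centre. The step needs C-alkylation at C9 and not at C7 or oxygen, which is secured because the enolate is generated only at C8–C9 and is trapped by a reactive iodide in THF–HMPA before proton transfer can move it.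

**Step 7**
Reactants: 13 cis-fused keto ester
Product: 14 [3α-(tert-butyldimethylsilyloxy)-4,4,10β-trimethyl-8-oxo-5β-decalin-9β-yl]acetic acid
Conditions: 85% aq. H3PO4, toluene, rt to 40 °C
Reagents that add atoms: none
Why: Acidolysis of the tert-butyl ester by alkyl–oxygen cleavage under conditions mild enough for a hindered secondary silyl ether; C9 can at most equilibrate to the favoured 9β configuration it already has.

**Step 8**
Reactants: 13 cis-fused keto ester
Product: 15 tert-butyl [3α-(tert-butyldimethylsilyloxy)-4,4,10β-trimethyl-8-methylene-5β-decalin-9β-yl]acetate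
Conditions: Ph3PCH3Br, KOtBu, toluene, 0 to 80 °C
Reagents that add atoms: methylenetriphenylphosphorane, C=P(c1ccccc1)(c1ccccc1)c1ccccc1
Why: Wittig methylenation of the C8 ketone; the tert-butyl ester is inert to the ylide and C9, though enolisable, is already in its preferred configuration.

**Step 9**
Reactants: 15 8-methylene ester
Product: 16 tert-butyl [3α-(tert-butyldimethylsilyloxy)-4,4,8α,10β-tetramethyl-5β-decalin-9β-yl]acetate (8β-H)
Conditions: Mn(dpm)3 (10 mol%; dpm = 2,2,6,6-tetramethylheptane-3,5-dionate), PhSiH3, tBuOOH, iPrOH, rt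
Reagents that add atoms: none
Why: Hydrogen-atom-transfer hydrogenation; a manganese hydride adds H to the terminal CH2 and the tertiary C8 radical is reduced under product-like control, so the methyl should take the equatorial 8α position, trans to the 9β arm and clear of a syn-diaxial clash with the 10β-methyl.

**Step 10**
Reactants: 16 8α-methyl ester
Product: 17 [3α-(tert-butyldimethylsilyloxy)-4,4,8α,10β-tetramethyl-5β-decalin-9β-yl]acetic acid
Conditions: 85% aq. H3PO4, toluene, rt to 40 °C
Reagents that add atoms: none
Why: Acidolysis of the tert-butyl ester as in step 7; no stereocentre is enolisable any more.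

**Step 11**
Reactants: 14 keto acid; 17 8α-methyl acid
Product: 18 1-[3α-(tert-butyldimethylsilyloxy)-4,4,10β-trimethyl-8-oxo-5β-decalin-9β-yl]-2-[3′α-(tert-butyldimethylsilyloxy)-4′,4′,8′α,10′β-tetramethyl-5′β-decalin-9′β-yl]ethane
Conditions: Pt anode, Pt cathode, undivided cell, constant current, KOH (0.1 equiv), MeOH–pyridine, 40 °C; 14 in threefold excess
Reagents that add atoms: none
Why: Mixed Kolbe electrolysis; anodic decarboxylation gives the primary C11 and C12 radicals, which couple at the electrode without touching a stereocentre, the excess of the cheaper acid 14 drives 17 into the cross-product, and this monoketone should separate easily from the diketone and ketone-free homodimers.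

**Step 12**
Reactants: 18 cross-coupled monoketone
Product: 20 Δ7-enol triflate of 18 (C8–OSO2CF3 with C7=C8), via potassium enolate 19 (not isolated)
Conditions: KN(SiMe3)2, THF, −78 °C; then PhNTf2, −78 to 0 °C; aq. NH4Cl
Reagents that add atoms: N-phenylbis(trifluoromethanesulfonimide), O=S(=O)(N(c1ccccc1)S(=O)(=O)C(F)(F)F)C(F)(F)F
Why: Kinetic enolisation with a bulky amide base takes the unhindered C7 methylene and not the tertiary, neopentyl C9–H, and O-triflation fixes the Δ7 regiochemistry.

**Step 13**
Reactants: 20 Δ7-enol triflate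
Product: 21 bis(tert-butyldimethylsilyl) ether of the target (Δ7, 8-methyl in the unsaturated half)
Conditions: MeMgBr, Fe(acac)3 (5 mol%), THF–NMP, −20 to 0 °C
Reagents that add atoms: methylmagnesium bromide, C[Mg]Br
Why: Iron-catalysed Kumada-type cross-coupling of an alkenyl triflate with a methyl Grignard reagent replaces OTf by CH3 without moving the double bond; the silyl ethers are inert.

**Step 14**
Reactants: 21 bis-silyl ether
Product: 22 target, 1-[3α-hydroxy-4,4,8,10β-tetramethyl-5β-Δ7-octalin-9β-yl]-2-[3′α-hydroxy-4′,4′,8′α,10′β-tetramethyl-5′β-decalin-9′β-yl]ethane (CNP0194061.2)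
Conditions: Bu4NF, THF, 60 °C
Reagents that add atoms: none
Why: Fluoride desilylation of both ethers; heating makes up for the hindered position next to the gem-dimethyl group and nothing else in the molecule reacts.

**Compound list**

1 | 6-methoxy-2-tetralone | COc1ccc2c(c1)CCC(=O)C2 | starting material
2 | iodomethane | CI | starting material
3 | 6-methoxy-1-methyl-2-tetralone (racemic) | COc1ccc2c(c1)CCC(=O)C2C | intermediate
4 | 6-methoxy-1,1-dimethyl-2-tetralone | COc1ccc2c(c1)CCC(=O)C2(C)C | intermediate
5 | (R)-6-methoxy-1,1-dimethyl-1,2,3,4-tetrahydronaphthalen-2-ol | COc1ccc2c(c1)CC[C@@H](O)C2(C)C | intermediate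
6 | (R)-6-methoxy-1,1-dimethyl-1,2,3,4,5,8-hexahydronaphthalen-2-ol (dihydroanisole) | COC1=CCC2=C(C1)CC[C@@H](O)C2(C)C | intermediate
7 | (R)-6-hydroxy-5,5-dimethyl-3,4,5,6,7,8-hexahydronaphthalen-2(1H)-one (Δ5(10)-8-one) | O=C1CCC2=C(C1)CC[C@@H](O)C2(C)C | intermediate
8 | (3R,5S)-3α-hydroxy-4,4-dimethyl-5β-Δ9(10)-octalin-8-one | O=C1CC[C@@H]2C(C)(C)[C@H](O)CCC2=C1 | intermediate
9 | (3R,5S)-3α-(tert-butyldimethylsilyloxy)-4,4-dimethyl-5β-Δ9(10)-octalin-8-one | O=C1CC[C@@H]2C(C)(C)[C@H](O[Si](C)(C)C(C)(C)C)CCC2=C1 | intermediate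
10 | tert-butyl bromoacetate | CC(C)(C)OC(=O)CBr | starting material
11 | tert-butyl iodoacetate | CC(C)(C)OC(=O)CI | intermediate
12 | lithium C8–C9 enolate of the cis-fused 10β-methyl decalone | [Li]OC1=C[C@@]2(C)CC[C@@H](O[Si](C)(C)C(C)(C)C)C(C)(C)[C@H]2CC1 | intermediate
13 | tert-butyl [3α-(tert-butyldimethylsilyloxy)-4,4,10β-trimethyl-8-oxo-5β-decalin-9β-yl]acetate | CC(C)(C)OC(=O)C[C@H]1C(=O)CC[C@@H]2C(C)(C)[C@H](O[Si](C)(C)C(C)(C)C)CC[C@@]21C | intermediate
14 | [3α-(tert-butyldimethylsilyloxy)-4,4,10β-trimethyl-8-oxo-5β-decalin-9β-yl]acetic acid | OC(=O)C[C@H]1C(=O)CC[C@@H]2C(C)(C)[C@H](O[Si](C)(C)C(C)(C)C)CC[C@@]21C | intermediate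
15 | tert-butyl [3α-(tert-butyldimethylsilyloxy)-4,4,10β-trimethyl-8-methylene-5β-decalin-9β-yl]acetate | CC(C)(C)OC(=O)C[C@H]1C(=C)CC[C@@H]2C(C)(C)[C@H](O[Si](C)(C)C(C)(C)C)CC[C@@]21C | intermediate
16 | tert-butyl [3α-(tert-butyldimethylsilyloxy)-4,4,8α,10β-tetramethyl-5β-decalin-9β-yl]acetate | CC(C)(C)OC(=O)C[C@H]1[C@H](C)CC[C@@H]2C(C)(C)[C@H](O[Si](C)(C)C(C)(C)C)CC[C@@]21C | intermediate
17 | [3α-(tert-butyldimethylsilyloxy)-4,4,8α,10β-tetramethyl-5β-decalin-9β-yl]acetic acid | OC(=O)C[C@H]1[C@H](C)CC[C@@H]2C(C)(C)[C@H](O[Si](C)(C)C(C)(C)C)CC[C@@]21C | intermediate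
18 | cross-coupled 8-oxo bis-silyl ether | O=C1CC[C@@H]2C(C)(C)[C@H](O[Si](C)(C)C(C)(C)C)CC[C@]2(C)[C@H]1CC[C@H]1[C@H](C)CC[C@@H]2C(C)(C)[C@H](O[Si](C)(C)C(C)(C)C)CC[C@@]21C | intermediate
19 | potassium Δ7-enolate of 18 | [K]OC1=CC[C@@H]2C(C)(C)[C@H](O[Si](C)(C)C(C)(C)C)CC[C@]2(C)[C@H]1CC[C@H]1[C@H](C)CC[C@@H]2C(C)(C)[C@H](O[Si](C)(C)C(C)(C)C)CC[C@@]21C | intermediate
20 | Δ7-enol triflate of 18 | O=S(=O)(OC1=CC[C@@H]2C(C)(C)[C@H](O[Si](C)(C)C(C)(C)C)CC[C@]2(C)[C@H]1CC[C@H]1[C@H](C)CC[C@@H]2C(C)(C)[C@H](O[Si](C)(C)C(C)(C)C)CC[C@@]21C)C(F)(F)F | intermediate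
21 | bis(tert-butyldimethylsilyl) ether of the target | CC1=CC[C@@H]2C(C)(C)[C@H](O[Si](C)(C)C(C)(C)C)CC[C@]2(C)[C@H]1CC[C@H]1[C@H](C)CC[C@@H]2C(C)(C)[C@H](O[Si](C)(C)C(C)(C)C)CC[C@@]21C | intermediate
22 | CNP0194061.2 | CC1=CC[C@@H]2C(C)(C)[C@H](O)CC[C@]2(C)[C@H]1CC[C@H]1[C@H](C)CC[C@@H]2C(C)(C)[C@H](O)CC[C@@]21C | target

**Step count.** 14 steps in total; longest linear sequence 12 steps (steps 1–4, 6, 8–14).

**Steps most likely to fail**

Step 6. The enolate next to the new quaternary centre may be alkylated too slowly, so that proton transfer to the product ketone scrambles the enolate (attack at C7 or twofold alkylation), and residual organocopper species may consume the iodoacetate. The fallback sets out from 9 and separates the two bond formations. Conjugate addition with MeMgBr, CuBr·SMe2 (catalytic), Me3SiCl and HMPA in THF at −78 °C should give the trimethylsilyl enol ether F1, which is isolated. MeLi in THF at 0 °C then regenerates the copper-free lithium enolate 12, and alkylation with 11 in THF–HMPA comes back to the route at 13. Should any 9α epimer appear, brief treatment with DBU would move it to the equatorial 9β arm.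

Step 11. Random pairing of the two radicals, together with over-oxidation at the anode or fouling of the electrode, may leave little cross-coupled material. The fallback sets out from 14 and 17 and replaces electrolysis by a nickel-catalysed decarboxylative alkyl–alkyl coupling. Acid 14 is condensed with N-hydroxyphthalimide (N,N′-diisopropylcarbodiimide, catalytic DMAP, CH2Cl2) to the redox-active ester F2. Acid 17 is converted by iododecarboxylation (PhI(OAc)2, I2, light, PhCl) into the primary iodide F3, and this by tBuLi at −78 °C followed by ZnCl2 into the dialkylzinc F4. F2 and F4 with NiCl2(dme) and 4,4′-di-tert-butyl-2,2′-bipyridine in THF–DMF at rt should give the cross-product only, returning at 18.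

Step 9. Hydrogen may be delivered to the C8 radical from the open equatorial α direction and not along the axial path beside the 10β-methyl, which would erode facial selectivity at C8. The fallback sets out from 15 and uses chelation in place of radical control: hydrogenation with [Ir(cod)(PCy3)(py)]PF6 under H2 in CH2Cl2, in which the ester carbonyl of the 9β arm binds iridium and delivers hydrogen to the β face of the exocyclic alkene. This gives 8β-H and 8α-methyl and comes back at 16; the detour makes no new compound (F0).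

**Further compounds**

F1 | step 6 | trimethylsilyl C8–C9 enol ether of the cis-fused 3α-silyloxy-4,4,10β-trimethyl-5β-decal-8-one | C[Si](C)(C)OC1=C[C@@]2(C)CC[C@@H](O[Si](C)(C)C(C)(C)C)C(C)(C)[C@H]2CC1
F2 | step 11 | N-hydroxyphthalimide ester of keto acid 14 | O=C(C[C@H]1C(=O)CC[C@@H]2C(C)(C)[C@H](O[Si](C)(C)C(C)(C)C)CC[C@@]21C)ON1C(=O)c2ccccc2C1=O
F3 | step 11 | 9β-(iodomethyl)-3α-(tert-butyldimethylsilyloxy)-4,4,8α,10β-tetramethyl-5β-decalin | IC[C@H]1[C@H](C)CC[C@@H]2C(C)(C)[C@H](O[Si](C)(C)C(C)(C)C)CC[C@@]21C
F4 | step 11 | bis{[3α-(tert-butyldimethylsilyloxy)-4,4,8α,10β-tetramethyl-5β-decalin-9β-yl]methyl}zinc | [Zn](C[C@H]1[C@H](C)CC[C@@H]2C(C)(C)[C@H](O[Si](C)(C)C(C)(C)C)CC[C@@]21C)C[C@H]1[C@H](C)CC[C@@H]2C(C)(C)[C@H](O[Si](C)(C)C(C)(C)C)CC[C@@]21C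
F0 | step 9 | none | none
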